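An hour in a tank is an average, not an age. The flasks and readings are these:

| flask | substrate | remark | time |
|---|---|---|---|
| ochre | 0.033 M | run made earlier |  |
| amber | 0.017 M | run made earlier |  |
| green | 0.025 M | run made earlier |  |
| Monday's | 0.033 M | a closed flask charged with all of it at once and left for 10 h | 10 h |
| Tuesday's | 0.033 M | a single well-mixed tank run continuously and read at steady state, 10 h in it on average |  |
| Thursday's | 0.033 M | a single well-mixed tank run continuously and read at steady state, 30.0 h in it on average |  |

- ochre (time / h: target / %): 1.50: 34; 3.00: 29; 5.00: 20; 6.00: 18; 8.00: 16; 10.0: 13
- amber (time / h: target / %): 1.50: 35; 3.00: 27; 5.00: 17; 6.00: 16; 8.00: 19; 10.0: 13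
- green (time / h: target / %): 1.50: 37; 3.00: 27; 5.00: 19; 6.00: 17; 8.00: 16; 10.0: 15

(standard deviation of a reading: 2 percentage points)

- the stated concentrations are those of everything mixed, before any reaction; amounts are the same in each set-up
- what was read earlier has a scatter of 2 percentage points, one standard deviation
- the earlier runs were made in a closed, stirred flask
- a reading or a percentage of target counts all its forms, free or not

1. the set-up with the highest amount of target at the outlet or at the end, in percent of the substrate put in ("none" if the first two lie within 2 percentage points) (Monday's / Tuesday's / Thursday's / none)
2. amount of target at the outlet or at the end, in percent of the substrate put in, Monday's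
3. amount of target at the outlet or at the end, in percent of the substrate put in, Tuesday's
4. amount of target at the outlet or at the end, in percent of the substrate put in, Thursday's

Here is the puzzle. Tuesday's tank has the ochre charge and as many hours on average as the last ochre reading, yet that reading of 13% is a poor guess for its outlet.

A well-mixed tank holds fluid of every age, and its exit-age distribution says how much of each. Define the old share φ, the fraction of the outlet older than the last reading at t_end, for a mean residence time τ. This is the quantity to carry:

φ = exp(−t_end/τ), Tuesday's 36.8%, Thursday's 71.7%

I treat each parcel as a small flask, an assumption of mine: charges from 0.017 M to 0.033 M give 13% to 15% at the last reading, with a scatter of 2 percentage points. As a crude reckoning of my own, let the younger fluid carry the ochre mean ȳ = 21.7% and the older fluid the last reading y_end: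

y_tank ≈ ȳ + φ·(y_end − ȳ)

Tuesday's: 18.5%
Thursday's: 15.5%

Monday's flask should match the ochre reading, so Tuesday's comes out highest.

The forecast says Tuesday's, with 14% for Monday's, 20% for Tuesday's and 14.5% for Thursday's. Its Tuesday figure stands above my 18.5%, and its Thursday figure, lower than my 15.5%, rests on a fall “which suggests a plateau near 12%”.

Tuesday's gives 20.2%, above Monday's 15.0% and Thursday's 13.1%, and my mix was 1.7 points below it.

substrate ⇌ isomer of the product (K = 5.40, k = 0.810 h⁻¹); target → over-reaction product (k = 7.50 × 10⁻⁴ h⁻¹); substrate ⇌ third isomer (K = 110, k = 0.160 h⁻¹); substrate ⇌ target (K = 1.40, k = 1.70 h⁻¹); substrate + target ⇌ idle adduct, settled at all times (K = 49.0 M⁻¹) Third isomer stands at 20.6% at Tuesday's outlet and 39.1% at Thursday's. With Thursday's old share of 71.7%, the mix rule turns that tank's result into a figure for its older fluid of 9.71%.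

(The readings were generated by integration with constants of no real substance, noise included.)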